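All runs were generated by integration with made-up constants; the scatter is artificial.

I chose to follow one thing in this flask, the rate at which D is lost, rather than any amount, and wrote it as k_D·c_D·c_Q.

| flask | D | Q | remark | time |
|---|---|---|---|---|
| Wednesday's | 1 M | 2 equiv | the very flask that is asked about, followed so far |  |
| Sunday's | 1 M | 3 equiv | run made earlier |  |
| flask | 1.0 M | 2.00 equiv |  | 8.0 h |

Wednesday's run (percent of the D charged)

| time / min | D / % | X / % |
|---|---|---|
| 5.00 | 97.3 | 0 |
| 10.0 | 92.9 | 4.4 |
| 25.0 | 87.0 | 10.6 |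
| 60.0 | 71.3 | 19.8 |

Sunday's run (percent of the D charged)

| time / h | D / % | X / % |
|---|---|---|
| 0.833 | 68.2 | 22.5 |
| 1.50 | 47.6 | 32.3 |
| 2.50 | 32.4 | 41.6 |
| 3.00 | 27.7 | 41.8 |

(scatter of a reading: 1 percentage point)

* amount of D at 8.0 h, in percent of the D charged
* amount of X at 8.0 h, in percent of the D charged
* amount of Z at 8.0 h, in percent of the D charged
* amount of L at 8.0 h, in percent of the D charged

- steps thought possible: D + Q -> X; D + Q -> Z; Q + X -> L; Q + Z -> L

Wednesday's run had D at 71.3% after 60.0 min. Each D lost takes one Q and each L made takes one more, so, leaving L aside, I took the mean c_Q in Wednesday's run as its charge less half the D lost over that time. That gave the loss constant, the sum of the two routes from D, read from this one scattered reading, as k_D = 0.182 L mol⁻¹ h⁻¹. The rate in this flask therefore starts at 0.364 M h⁻¹, and two things slow it: the fraction of D left and the fraction of Q left. D, charged at 1.0 M against 2.00 M of Q, is the limiting reagent for the first addition.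

Over 8.0 h I judged the mean c_Q to be 1.33 M, which left a D factor of 14.3%. I reckoned the Q factor at 57.2% with L uncounted, and any L lowers it further. Together they put the final rate at 0.0818 of the start, or 0.0298 M h⁻¹.

The forecast gave D 16.5%, somewhat more than my figure, with X 43.5%, Z 11% and L 29%, and it said of its weak point: “Z was never measured, so Z→L is a guess”.

The flask gave D 15.8%, X 44.1%, Z 22.7% and L 17.4%.

    D + Q → X (k = 0.00210 L mol⁻¹ min⁻¹)
    D + Q → Z (k = 7.90 × 10⁻⁴ L mol⁻¹ min⁻¹)
    Q + X → L (k = 8.20 × 10⁻⁴ L mol⁻¹ min⁻¹)
    Q + Z → L (k = 2.90 × 10⁻⁵ L mol⁻¹ min⁻¹)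

The half-life of Z by the path from Q + Z to L, with the other concentrations as charged, is 200 h, long against 8.0 h. With D at 15.8% and Q at 49% of its charge, k_D puts the rate at 8.0 h at 0.0283 M h⁻¹. Taking c_Q as the mean of its values at 8.0 h and 20 h, the same k_D carries D to 2.60% at 20 h, and the same flask left that long holds 3.03%.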